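## Plan

- Ring labels: oxolane 1 bears ring A (in the benzyl group on C4) and ring B (aryl on C2); oxolane 2 bears ring C (in the benzyl group on C4) and ring D (aryl on C2); rings B and C form the biaryl.
- Retrosynthesis: the benzyl ethers on the phenols of rings A and C come off last. Before that, both oxolanes (O1, C2 aryl-bearing, C3, C4 carbinol, C5) are opened at O1–C2. This works because each C2 is a benzylic carbon para to a phenolic OH (rings B and D) and is linked through C3–C4 to the C5 that carries O1, so it can arise from an ArCH2 group and the CH2OH on the carbinol carbon.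
- The open-chain dimer is traced back to two γ-lactones (the four primary CH2OH groups), then cut at the ring B–ring C bond, then in each lactone at the Cα–benzyl and Cα–O bonds.
- Forward: two (R)-β-benzyl-γ-butyrolactones are made (Stobbe condensation, asymmetric hydrogenation, reduction), then hydroxylated, protected and benzylated. One is borylated, the halves are joined (Suzuki–Miyaura), deprotected and reduced; both oxolanes then close in one operation, and hydrogenolysis finishes.
- Stereochemistry: C3 of each oxolane comes from the rhodium-catalysed hydrogenation, C4 from enolate benzylation anti to the β-benzyl group, C2 from the ring closure under control of C3.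

Key step: step 23

Assumption: the (4S,5S) antipode of MOD-DIOP is taken as the one that delivers the (R) acids 5 and 16 (otherwise the antipodal ligand is used), and step 23 is written through the bis(quinone methide) 29 although the two oxidation–closure events probably follow one another.

## Route

**Fragment 1 (rings A and B)**

Step 1
Reactants: 1 5-bromovanillin (3-bromo-4-hydroxy-5-methoxybenzaldehyde)
Product: 2 3-bromo-5-methoxy-4-(methoxymethoxy)benzaldehyde
Conditions: MOMCl (1.3 equiv), iPr2NEt (1.6 equiv), CH2Cl2, 0 °C → rt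
Reagents that add atoms: chloromethyl methyl ether (MOMCl), COCCl
Why: O-alkylation of the acidic phenol (Williamson-type) should give the MOM acetal, which tolerates the bases, hydrides and palladium steps ahead and is later removed by acid in the presence of aryl benzyl ethers.

Step 2
Reactants: 2 3-bromo-5-methoxy-4-(methoxymethoxy)benzaldehyde; 3 diethyl succinate
Product: 4 (E)-4-[3-bromo-5-methoxy-4-(methoxymethoxy)phenyl]-3-(ethoxycarbonyl)but-3-enoic acid
Conditions: KOtBu (1.3 equiv), tBuOH, reflux; then cold 1 M HCl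
Reagents that add atoms: none
Why: Stobbe condensation, in which the succinate enolate adds to the aldehyde, the aldolate lactonises and base-induced ring opening should give the (E)-alkylidene half ester with the free acid on the CH2 arm.

Step 3
Reactants: 4 (E)-4-[3-bromo-5-methoxy-4-(methoxymethoxy)phenyl]-3-(ethoxycarbonyl)but-3-enoic acid
Product: 5 (R)-4-[3-bromo-5-methoxy-4-(methoxymethoxy)phenyl]-3-(ethoxycarbonyl)butanoic acid
Conditions: H2 (5 atm), [Rh(cod)2]BF4 (1 mol %), (4S,5S)-MOD-DIOP (1.1 mol %), Et3N (1 equiv), MeOH, 30 °C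
Reagents that add atoms: none
Why: Rhodium-catalysed asymmetric hydrogenation of a Stobbe (itaconate-type) half ester, in which the carboxylate anchors the alkene to rhodium and the chiral diphosphine exposes one face, should set the (R) centre that becomes C3 of oxolane 1 while leaving the aryl bromide untouched.

Step 4
Reactants: 5 (R)-4-[3-bromo-5-methoxy-4-(methoxymethoxy)phenyl]-3-(ethoxycarbonyl)butanoic acid
Product: 7 (R)-4-[3-bromo-5-methoxy-4-(methoxymethoxy)benzyl]dihydrofuran-2(3H)-one, via hydroxy acid 6 (not isolated)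
Conditions: KOH (1.0 equiv), EtOH; CaCl2, NaBH4 (Ca(BH4)2 formed in the flask), EtOH, −10 °C → rt; then 1 M HCl, 0 °C → rt
Reagents that add atoms: none
Why: Chemoselective borohydride reduction of the ester beside the unreactive carboxylate, followed by acid-induced lactonisation of the γ-hydroxy acid, should give the β-benzyl lactone without touching the stereocentre.

Step 5
Reactants: 7 (R)-4-[3-bromo-5-methoxy-4-(methoxymethoxy)benzyl]dihydrofuran-2(3H)-one
Product: 8 (3R,4S)-4-[3-bromo-5-methoxy-4-(methoxymethoxy)benzyl]-3-hydroxydihydrofuran-2(3H)-one (OH trans to the benzyl group)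
Conditions: NaN(SiMe3)2 (1.2 equiv), THF, −78 °C; 2-(phenylsulfonyl)-3-phenyloxaziridine (1.5 equiv), −78 °C; AcOH quench
Reagents that add atoms: 2-(phenylsulfonyl)-3-phenyloxaziridine, O=S(=O)(c1ccccc1)N1OC1c1ccccc1
Why: Enolate hydroxylation with an N-sulfonyloxaziridine (Davis oxidation) should deliver oxygen anti to the β-benzyl group, although this centre becomes planar again in step 8 and its configuration is of no consequence.

Step 6
Reactants: 8 (3R,4S)-4-[3-bromo-5-methoxy-4-(methoxymethoxy)benzyl]-3-hydroxydihydrofuran-2(3H)-one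
Product: 9 (3R,4S)-4-[3-bromo-5-methoxy-4-(methoxymethoxy)benzyl]-3-(methoxymethoxy)dihydrofuran-2(3H)-one
Conditions: MOMCl (3 equiv), iPr2NEt (4 equiv), CH2Cl2, 0 → 40 °C
Reagents that add atoms: chloromethyl methyl ether (MOMCl), COCCl
Why: Acetal protection of the secondary alcohol should leave a single acidic site for the next enolisation and uses a group that cannot migrate to the enolate oxygen.

Step 7
Reactants: 10 [4-(benzyloxy)-3-methoxyphenyl]methanol
Product: 11 4-(benzyloxy)-3-methoxybenzyl bromide
Conditions: PBr3 (0.4 equiv), Et2O, 0 °C; used directly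
Reagents that add atoms: phosphorus tribromide, BrP(Br)Br
Why: Conversion of a benzylic alcohol into the bromide through its bromophosphite (SN2) is routine for electron-rich benzyl alcohols.

Step 8
Reactants: 9 (3R,4S)-4-[3-bromo-5-methoxy-4-(methoxymethoxy)benzyl]-3-(methoxymethoxy)dihydrofuran-2(3H)-one; 11 4-(benzyloxy)-3-methoxybenzyl bromide
Product: 12 (3S,4S)-3-[4-(benzyloxy)-3-methoxybenzyl]-4-[3-bromo-5-methoxy-4-(methoxymethoxy)benzyl]-3-(methoxymethoxy)dihydrofuran-2(3H)-one (fragment 1; the two benzyl groups trans)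
Conditions: LiN(iPr)2 (1.15 equiv), THF, −78 °C; then 11 (1.3 equiv), DMPU (3 equiv), −78 → −30 °C
Reagents that add atoms: none
Why: Alkylation of the α-alkoxy lactone lithium enolate (1,2-induction) should occur on the face opposite the β-benzyl group, so the new benzyl group ends trans to it and the fully substituted carbon that becomes C4 of oxolane 1 is set as (S).

**Fragment 2 (rings C and D)**

Step 9
Reactants: 13 vanillin
Product: 14 3-methoxy-4-(methoxymethoxy)benzaldehyde
Conditions: MOMCl (1.3 equiv), iPr2NEt (1.6 equiv), CH2Cl2, 0 °C → rt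
Reagents that add atoms: chloromethyl methyl ether (MOMCl), COCCl
Why: Same Williamson-type phenol protection as in step 1.

Step 10
Reactants: 14 3-methoxy-4-(methoxymethoxy)benzaldehyde; 3 diethyl succinate
Product: 15 (E)-3-(ethoxycarbonyl)-4-[3-methoxy-4-(methoxymethoxy)phenyl]but-3-enoic acid
Conditions: KOtBu (1.3 equiv), tBuOH, reflux; then cold 1 M HCl
Reagents that add atoms: none
Why: Stobbe condensation as in step 2.

Step 11
Reactants: 15 (E)-3-(ethoxycarbonyl)-4-[3-methoxy-4-(methoxymethoxy)phenyl]but-3-enoic acid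
Product: 16 (R)-3-(ethoxycarbonyl)-4-[3-methoxy-4-(methoxymethoxy)phenyl]butanoic acid
Conditions: H2 (5 atm), [Rh(cod)2]BF4 (1 mol %), (4S,5S)-MOD-DIOP (1.1 mol %), Et3N (1 equiv), MeOH, 30 °C
Reagents that add atoms: none
Why: The same rhodium-catalysed asymmetric hydrogenation as in step 3 should set the (R) centre that becomes C3 of oxolane 2.

Step 12
Reactants: 16 (R)-3-(ethoxycarbonyl)-4-[3-methoxy-4-(methoxymethoxy)phenyl]butanoic acid
Product: 18 (R)-4-[3-methoxy-4-(methoxymethoxy)benzyl]dihydrofuran-2(3H)-one, via hydroxy acid 17 (not isolated)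
Conditions: KOH (1.0 equiv), EtOH; CaCl2, NaBH4 (Ca(BH4)2 formed in the flask), EtOH, −10 °C → rt; then 1 M HCl, 0 °C → rt
Reagents that add atoms: none
Why: Carboxylate-sparing borohydride reduction of the ester and lactonisation, as in step 4.

Step 13
Reactants: 18 (R)-4-[3-methoxy-4-(methoxymethoxy)benzyl]dihydrofuran-2(3H)-one
Product: 19 (3R,4S)-3-hydroxy-4-[3-methoxy-4-(methoxymethoxy)benzyl]dihydrofuran-2(3H)-one
Conditions: NaN(SiMe3)2 (1.2 equiv), THF, −78 °C; 2-(phenylsulfonyl)-3-phenyloxaziridine (1.5 equiv), −78 °C; AcOH quench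
Reagents that add atoms: 2-(phenylsulfonyl)-3-phenyloxaziridine, O=S(=O)(c1ccccc1)N1OC1c1ccccc1
Why: Davis oxidation of the sodium enolate anti to the β-benzyl group, as in step 5, with the same inconsequential configuration at the new carbinol centre.

Step 14
Reactants: 19 (3R,4S)-3-hydroxy-4-[3-methoxy-4-(methoxymethoxy)benzyl]dihydrofuran-2(3H)-one
Product: 20 (3R,4S)-3-(methoxymethoxy)-4-[3-methoxy-4-(methoxymethoxy)benzyl]dihydrofuran-2(3H)-one
Conditions: MOMCl (3 equiv), iPr2NEt (4 equiv), CH2Cl2, 0 → 40 °C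
Reagents that add atoms: chloromethyl methyl ether (MOMCl), COCCl
Why: Acetal protection of the secondary alcohol as in step 6.

Step 15
Reactants: 1 5-bromovanillin
Product: 21 4-(benzyloxy)-3-bromo-5-methoxybenzaldehyde
Conditions: BnBr (1.1 equiv), K2CO3 (1.5 equiv), DMF, rt
Reagents that add atoms: benzyl bromide, BrCc1ccccc1
Why: Williamson ether synthesis on the phenoxide should install the benzyl ether that stays on ring C until the last step.

Step 16
Reactants: 21 4-(benzyloxy)-3-bromo-5-methoxybenzaldehyde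
Product: 22 [4-(benzyloxy)-3-bromo-5-methoxyphenyl]methanol
Conditions: NaBH4, MeOH/THF, 0 °C
Reagents that add atoms: none
Why: Borohydride reduction of an aryl aldehyde leaves the aryl bromide and the benzyl ether untouched.

Step 17
Reactants: 22 [4-(benzyloxy)-3-bromo-5-methoxyphenyl]methanol
Product: 23 4-(benzyloxy)-3-bromo-5-methoxybenzyl bromide
Conditions: PBr3 (0.4 equiv), Et2O, 0 °C; used directly
Reagents that add atoms: phosphorus tribromide, BrP(Br)Br
Why: Benzylic alcohol to bromide through the bromophosphite, as in step 7.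

Step 18
Reactants: 20 (3R,4S)-3-(methoxymethoxy)-4-[3-methoxy-4-(methoxymethoxy)benzyl]dihydrofuran-2(3H)-one; 23 4-(benzyloxy)-3-bromo-5-methoxybenzyl bromide
Product: 24 (3S,4S)-3-[4-(benzyloxy)-3-bromo-5-methoxybenzyl]-3-(methoxymethoxy)-4-[3-methoxy-4-(methoxymethoxy)benzyl]dihydrofuran-2(3H)-one (the two benzyl groups trans)
Conditions: LiN(iPr)2 (1.15 equiv), THF, −78 °C; then 23 (1.3 equiv), DMPU (3 equiv), −78 → −30 °C
Reagents that add atoms: none
Why: Enolate alkylation anti to the β-benzyl group, as in step 8, should set the fully substituted carbon that becomes C4 of oxolane 2 as (S), the benzylic bromide reacting in preference to the aryl bromide.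

Step 19
Reactants: 24 (3S,4S)-3-[4-(benzyloxy)-3-bromo-5-methoxybenzyl]-3-(methoxymethoxy)-4-[3-methoxy-4-(methoxymethoxy)benzyl]dihydrofuran-2(3H)-one
Product: 25 pinacol boronate of 24 (fragment 2; 4,4,5,5-tetramethyl-1,3,2-dioxaborolan-2-yl in place of Br on ring C)
Conditions: B2pin2 (1.3 equiv), PdCl2(dppf) (5 mol %), KOAc (3 equiv), 1,4-dioxane, 85 °C
Reagents that add atoms: bis(pinacolato)diboron, CC1(C)OB(OC1(C)C)B1OC(C)(C)C(C)(C)O1
Why: Miyaura borylation (oxidative addition of the aryl bromide to zerovalent palladium, acetate-assisted transmetalation from the diboron, reductive elimination) uses a base weak enough for the lactone and the acetals.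

**Union and endgame**

Step 20
Reactants: 12 fragment 1 bromide; 25 fragment 2 boronate
Product: 26 protected biaryl bis-lactone (C5 of ring B, ortho to its OMOM group, bonded to C5 of ring C, ortho to its benzyloxy group; both lactones (3S,4S); four MOM ethers and two benzyl ethers retained)
Conditions: Pd(OAc)2 (5 mol %), SPhos (10 mol %), K3PO4 (3 equiv), toluene/H2O 10:1, 80 °C; dilute HCl work-up
Reagents that add atoms: none
Why: Suzuki–Miyaura cross-coupling with a bulky electron-rich biarylphosphine suits partners that carry an oxygen substituent ortho to the reacting carbon, and with one ortho substituent per ring the new axis rotates freely, so no new stereogenic element arises.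

Step 21
Reactants: 26 protected biaryl bis-lactone
Product: 27 biaryl bis(hydroxy lactone) diphenol (both lactones (3S,4S)-3-hydroxy; free phenols on rings B and D; benzyl ethers on rings A and C)
Conditions: HCl (3 M in MeOH), THF, 45 °C
Reagents that add atoms: none
Why: Acid-catalysed transacetalisation to methanol should cleave all four MOM ethers while aryl benzyl ethers and γ-lactones persist, and doing so before the reduction avoids methylene-acetal formation with a neighbouring free hydroxyl.

Step 22
Reactants: 27 biaryl bis(hydroxy lactone) diphenol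
Product: 28 seco dimer: ring B–ring C biaryl carrying two (2S,3S)-2,3-bis(arylmethyl)butane-1,2,4-triol units (rings B and D free phenols, rings A and C benzyl ethers)
Conditions: LiAlH4 (8 equiv), THF, 0 °C → rt; aqueous potassium sodium tartrate work-up
Reagents that add atoms: none
Why: Hydride reduction of both γ-lactones to 1,4-diols should place a CH2OH on each carbinol carbon and on each C3, with phenols and tertiary alcohols merely held as aluminates and no epimerisable centre present.

Step 23
Reactants: 28 seco dimer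
Product: 30 bis-oxolane dibenzyl ether (both oxolanes (2S,3R,4S); free phenols on rings B and D; benzyl ethers on rings A and C), via bis(quinone methide) 29 (not isolated)
Conditions: DDQ (2.1 equiv), 1,4-dioxane, rt, dark, argon; aqueous NaHCO3 work-up
Reagents that add atoms: none
Why: DDQ oxidises each 4-alkyl-2-methoxyphenol unit (rings B and D) at its benzylic CH2 by net hydride loss to a para-quinone methide, and the primary hydroxyl of the CH2OH on the carbinol carbon adds to the exocyclic carbon, restoring the arene and forming O1–C2. The closest known reaction type is the DDQ oxidation of 4-alkylphenols to para-quinone methides with intramolecular capture by an alcohol, as used to close 2-aryloxolane lignans from open-chain dibenzylbutane diols. Each of the two oxolanes closes by a 5-exo-trig oxa-1,6-conjugate addition. Each new C2 stereocentre is controlled by the neighbouring C3 stereocentre, since in the envelope transition state the future aryl group lies pseudo-equatorial, trans to the C3 hydroxymethyl group and on the face opposite the C4 benzyl group, and reversibility of the capture makes this (2S) isomer the thermodynamic outcome as well. The step needs oxidation at only two of the four benzylic CH2 groups and capture by one of three hydroxyls per half: only rings B and D carry free phenols, the benzyl ethers of rings A and C cannot form quinone methides and lose hydride far more slowly, and attack by the tertiary hydroxyl or the C3 hydroxymethyl would give strained oxetanes. Over-oxidation of the product para-hydroxybenzylic ethers is held back by using close to two equivalents of oxidant at room temperature.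

Step 24
Reactants: 30 bis-oxolane dibenzyl ether
Product: 31 CNP0269573.1
Conditions: H2 (1 atm), 10% Pd/C, EtOAc/EtOH, rt; stopped after uptake of two equivalents
Reagents that add atoms: none
Why: Hydrogenolysis of aryl benzyl ethers on palladium is faster than cleavage of the cyclic benzylic C2–O1 bonds, so the two phenols of rings A and C should be released with the oxolanes intact.

## Compound list

1 | 5-bromovanillin | COc1cc(C=O)cc(Br)c1O | starting material
2 | 3-bromo-5-methoxy-4-(methoxymethoxy)benzaldehyde | COCOc1c(Br)cc(C=O)cc1OC | intermediate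
3 | diethyl succinate | CCOC(=O)CCC(=O)OCC | starting material
4 | (E)-4-[3-bromo-5-methoxy-4-(methoxymethoxy)phenyl]-3-(ethoxycarbonyl)but-3-enoic acid | CCOC(=O)/C(CC(=O)O)=C/c1cc(OC)c(OCOC)c(Br)c1 | intermediate
5 | (R)-4-[3-bromo-5-methoxy-4-(methoxymethoxy)phenyl]-3-(ethoxycarbonyl)butanoic acid | CCOC(=O)[C@H](Cc1cc(OC)c(OCOC)c(Br)c1)CC(=O)O | intermediate
6 | (R)-4-[3-bromo-5-methoxy-4-(methoxymethoxy)phenyl]-3-(hydroxymethyl)butanoic acid | OC[C@H](Cc1cc(OC)c(OCOC)c(Br)c1)CC(=O)O | intermediate (not isolated)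
7 | (R)-4-[3-bromo-5-methoxy-4-(methoxymethoxy)benzyl]dihydrofuran-2(3H)-one | O=C1C[C@@H](Cc2cc(OC)c(OCOC)c(Br)c2)CO1 | intermediate
8 | (3R,4S)-4-[3-bromo-5-methoxy-4-(methoxymethoxy)benzyl]-3-hydroxydihydrofuran-2(3H)-one | O=C1[C@H](O)[C@@H](Cc2cc(OC)c(OCOC)c(Br)c2)CO1 | intermediate
9 | (3R,4S)-4-[3-bromo-5-methoxy-4-(methoxymethoxy)benzyl]-3-(methoxymethoxy)dihydrofuran-2(3H)-one | O=C1[C@H](OCOC)[C@@H](Cc2cc(OC)c(OCOC)c(Br)c2)CO1 | intermediate
10 | [4-(benzyloxy)-3-methoxyphenyl]methanol | COc1cc(CO)ccc1OCc1ccccc1 | starting material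
11 | 4-(benzyloxy)-3-methoxybenzyl bromide | COc1cc(CBr)ccc1OCc1ccccc1 | intermediate
12 | (3S,4S)-3-[4-(benzyloxy)-3-methoxybenzyl]-4-[3-bromo-5-methoxy-4-(methoxymethoxy)benzyl]-3-(methoxymethoxy)dihydrofuran-2(3H)-one | O=C1[C@@](Cc2ccc(OCc3ccccc3)c(OC)c2)(OCOC)[C@@H](Cc2cc(OC)c(OCOC)c(Br)c2)CO1 | intermediate
13 | vanillin | COc1cc(C=O)ccc1O | starting material
14 | 3-methoxy-4-(methoxymethoxy)benzaldehyde | COCOc1ccc(C=O)cc1OC | intermediate
15 | (E)-3-(ethoxycarbonyl)-4-[3-methoxy-4-(methoxymethoxy)phenyl]but-3-enoic acid | CCOC(=O)/C(CC(=O)O)=C/c1ccc(OCOC)c(OC)c1 | intermediate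
16 | (R)-3-(ethoxycarbonyl)-4-[3-methoxy-4-(methoxymethoxy)phenyl]butanoic acid | CCOC(=O)[C@H](Cc1ccc(OCOC)c(OC)c1)CC(=O)O | intermediate
17 | (R)-3-(hydroxymethyl)-4-[3-methoxy-4-(methoxymethoxy)phenyl]butanoic acid | OC[C@H](Cc1ccc(OCOC)c(OC)c1)CC(=O)O | intermediate (not isolated)
18 | (R)-4-[3-methoxy-4-(methoxymethoxy)benzyl]dihydrofuran-2(3H)-one | O=C1C[C@@H](Cc2ccc(OCOC)c(OC)c2)CO1 | intermediate
19 | (3R,4S)-3-hydroxy-4-[3-methoxy-4-(methoxymethoxy)benzyl]dihydrofuran-2(3H)-one | O=C1[C@H](O)[C@@H](Cc2ccc(OCOC)c(OC)c2)CO1 | intermediate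
20 | (3R,4S)-3-(methoxymethoxy)-4-[3-methoxy-4-(methoxymethoxy)benzyl]dihydrofuran-2(3H)-one | O=C1[C@H](OCOC)[C@@H](Cc2ccc(OCOC)c(OC)c2)CO1 | intermediate
21 | 4-(benzyloxy)-3-bromo-5-methoxybenzaldehyde | COc1cc(C=O)cc(Br)c1OCc1ccccc1 | intermediate
22 | [4-(benzyloxy)-3-bromo-5-methoxyphenyl]methanol | COc1cc(CO)cc(Br)c1OCc1ccccc1 | intermediate
23 | 4-(benzyloxy)-3-bromo-5-methoxybenzyl bromide | COc1cc(CBr)cc(Br)c1OCc1ccccc1 | intermediate
24 | (3S,4S)-3-[4-(benzyloxy)-3-bromo-5-methoxybenzyl]-3-(methoxymethoxy)-4-[3-methoxy-4-(methoxymethoxy)benzyl]dihydrofuran-2(3H)-one | O=C1[C@@](Cc2cc(Br)c(OCc3ccccc3)c(OC)c2)(OCOC)[C@@H](Cc2ccc(OCOC)c(OC)c2)CO1 | intermediate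
25 | pinacol boronate of 24 | O=C1[C@@](Cc2cc(B3OC(C)(C)C(C)(C)O3)c(OCc3ccccc3)c(OC)c2)(OCOC)[C@@H](Cc2ccc(OCOC)c(OC)c2)CO1 | intermediate
26 | protected biaryl bis-lactone | O=C1[C@@](Cc2ccc(OCc3ccccc3)c(OC)c2)(OCOC)[C@@H](Cc2cc(OC)c(OCOC)c(-c3cc(C[C@@]4(OCOC)C(=O)OC[C@@H]4Cc4ccc(OCOC)c(OC)c4)cc(OC)c3OCc3ccccc3)c2)CO1 | intermediate
27 | biaryl bis(hydroxy lactone) diphenol | O=C1[C@@](Cc2ccc(OCc3ccccc3)c(OC)c2)(O)[C@@H](Cc2cc(OC)c(O)c(-c3cc(C[C@@]4(O)C(=O)OC[C@@H]4Cc4ccc(O)c(OC)c4)cc(OC)c3OCc3ccccc3)c2)CO1 | intermediate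
28 | seco dimer (key-step precursor) | COc1cc(C[C@@](O)(CO)[C@H](CO)Cc2cc(OC)c(O)c(-c3cc(C[C@@](O)(CO)[C@H](CO)Cc4ccc(O)c(OC)c4)cc(OC)c3OCc3ccccc3)c2)ccc1OCc1ccccc1 | intermediate
29 | bis(quinone methide) of 28 (exocyclic alkene geometry not defined) | COc1cc(C[C@@](O)(CO)[C@H](CO)C=C2C=C(OC)C(=O)C(c3cc(C[C@@](O)(CO)[C@H](CO)C=C4C=CC(=O)C(OC)=C4)cc(OC)c3OCc3ccccc3)=C2)ccc1OCc1ccccc1 | intermediate (not isolated)
30 | bis-oxolane dibenzyl ether (key-step product) | COc1cc(C[C@@]2(O)CO[C@H](c3cc(OC)c(O)c(-c4cc(C[C@@]5(O)CO[C@H](c6ccc(O)c(OC)c6)[C@H]5CO)cc(OC)c4OCc4ccccc4)c3)[C@H]2CO)ccc1OCc1ccccc1 | intermediate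
31 | CNP0269573.1 | COc1cc(C[C@@]2(O)CO[C@H](c3cc(OC)c(O)c(-c4cc(C[C@@]5(O)CO[C@H](c6ccc(O)c(OC)c6)[C@H]5CO)cc(OC)c4O)c3)[C@H]2CO)ccc1O | target

## Step count and risks

Total: 24 steps. Longest linear sequence: 13 steps (from vanillin 13: steps 9–14 and 18–24).

**1. Step 23 (key step).** Several processes can go wrong here:
- oxidation may continue at the para-hydroxybenzylic C2–H of an oxolane that has already closed while the other phenol is still unreacted;
- hydride may be lost slowly from the benzyl-ether rings A and C;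
- if the medium turns acidic, a quinone methide may be captured at carbon (Friedel–Crafts) by ring A or C instead of at oxygen;
- facial control at C2 may be incomplete.

With two events required on one polar molecule, these losses multiply. The fallback closes each oxolane before the biaryl bond is made:
- Setting out from bromide 12, HCl in MeOH should remove both MOM groups to give the hydroxy lactone phenol F1. LiBH4 in THF, which leaves the aryl bromide alone, should give the triol F2, and one equivalent of DDQ in dioxane the bromo-oxolane F3.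
- Bromide 24 is taken through the same three operations to the hydroxy lactone phenol F4, the triol F5 and the bromo-oxolane F6. F6 is then borylated (B2pin2, PdCl2(dppf), KOAc, dioxane) to the boronate F7.
- Suzuki–Miyaura coupling of F3 with F7 (Pd(OAc)2, SPhos, K3PO4, dioxane/H2O) rejoins the route at 30.

Each oxidation then involves a single phenol, the oxidant can be dosed exactly, and any C2 epimer is removed on a small, less polar compound.

**2. Step 8 (step 18 is the same reaction on the other half and shares risk and remedy).** Carbon–carbon bond formation at the fully substituted enolate carbon may be slow. The labile electron-rich benzylic bromide could then decompose, proton transfer could return 9, or attack syn to the β-benzyl group could erode the diastereoselectivity. The fallback omits the O-protection and alkylates the more nucleophilic alkoxide–enolate dianion, a mode of benzylation known for α-hydroxy-β-benzyl-γ-butyrolactones that keeps the same facial bias. Setting out from hydroxy lactone 8, LiN(iPr)2 (2.2 equiv) in THF/DMPU and bromide 11 should give the tertiary alcohol F8; MOMCl, iPr2NEt and NaI at 50 °C convert it into 12. For step 18 the same sequence leads from 19 and 23 through the tertiary alcohol F9 to 24.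

**3. Step 24.** Hydrogenolysis may run on from the aryl benzyl ethers into the benzylic C2–O1 bonds of the oxolanes, which the electron-rich para-hydroxyaryl groups make prone to reductive ring opening. The fallback sets out from 30: Ac2O in pyridine should acylate the two phenols and the two primary hydroxyls to the tetraacetate F10, whose para-acetoxyaryl groups make the C2–O1 bonds less easily cleaved. Hydrogenolysis (H2, 10% Pd/C, EtOAc) then gives the diphenol tetraacetate F11, and methanolysis (K2CO3, MeOH, 0 °C) rejoins the route at the target 31.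

## Further compounds

F1 | step 23 | (3S,4S)-3-[4-(benzyloxy)-3-methoxybenzyl]-4-(3-bromo-4-hydroxy-5-methoxybenzyl)-3-hydroxydihydrofuran-2(3H)-one | O=C1[C@@](Cc2ccc(OCc3ccccc3)c(OC)c2)(O)[C@@H](Cc2cc(OC)c(O)c(Br)c2)CO1
F2 | step 23 | (2S,3S)-2-[4-(benzyloxy)-3-methoxybenzyl]-3-(3-bromo-4-hydroxy-5-methoxybenzyl)butane-1,2,4-triol | COc1cc(C[C@@](O)(CO)[C@H](CO)Cc2cc(OC)c(O)c(Br)c2)ccc1OCc1ccccc1
F3 | step 23 | (2S,3R,4S)-4-[4-(benzyloxy)-3-methoxybenzyl]-2-(3-bromo-4-hydroxy-5-methoxyphenyl)-3-(hydroxymethyl)oxolan-4-ol | COc1cc(C[C@@]2(O)CO[C@H](c3cc(OC)c(O)c(Br)c3)[C@H]2CO)ccc1OCc1ccccc1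
F4 | step 23 | (3S,4S)-3-[4-(benzyloxy)-3-bromo-5-methoxybenzyl]-3-hydroxy-4-(4-hydroxy-3-methoxybenzyl)dihydrofuran-2(3H)-one | O=C1[C@@](Cc2cc(Br)c(OCc3ccccc3)c(OC)c2)(O)[C@@H](Cc2ccc(O)c(OC)c2)CO1
F5 | step 23 | (2S,3S)-2-[4-(benzyloxy)-3-bromo-5-methoxybenzyl]-3-(4-hydroxy-3-methoxybenzyl)butane-1,2,4-triol | COc1cc(C[C@@](O)(CO)[C@H](CO)Cc2ccc(O)c(OC)c2)cc(Br)c1OCc1ccccc1
F6 | step 23 | (2S,3R,4S)-4-[4-(benzyloxy)-3-bromo-5-methoxybenzyl]-2-(4-hydroxy-3-methoxyphenyl)-3-(hydroxymethyl)oxolan-4-ol | COc1cc(C[C@@]2(O)CO[C@H](c3ccc(O)c(OC)c3)[C@H]2CO)cc(Br)c1OCc1ccccc1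
F7 | step 23 | pinacol boronate of F6 (Bpin in place of Br) | COc1cc(C[C@@]2(O)CO[C@H](c3ccc(O)c(OC)c3)[C@H]2CO)cc(B2OC(C)(C)C(C)(C)O2)c1OCc1ccccc1
F8 | step 8 | (3S,4S)-3-[4-(benzyloxy)-3-methoxybenzyl]-4-[3-bromo-5-methoxy-4-(methoxymethoxy)benzyl]-3-hydroxydihydrofuran-2(3H)-one | O=C1[C@@](Cc2ccc(OCc3ccccc3)c(OC)c2)(O)[C@@H](Cc2cc(OC)c(OCOC)c(Br)c2)CO1
F9 | step 18 | (3S,4S)-3-[4-(benzyloxy)-3-bromo-5-methoxybenzyl]-3-hydroxy-4-[3-methoxy-4-(methoxymethoxy)benzyl]dihydrofuran-2(3H)-one | O=C1[C@@](Cc2cc(Br)c(OCc3ccccc3)c(OC)c2)(O)[C@@H](Cc2ccc(OCOC)c(OC)c2)CO1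
F10 | step 24 | tetraacetate of 30 (acetates on the phenols of rings B and D and on both primary hydroxyls) | COc1cc(C[C@@]2(O)CO[C@H](c3cc(OC)c(OC(C)=O)c(-c4cc(C[C@@]5(O)CO[C@H](c6ccc(OC(C)=O)c(OC)c6)[C@H]5COC(C)=O)cc(OC)c4OCc4ccccc4)c3)[C@H]2COC(C)=O)ccc1OCc1ccccc1
F11 | step 24 | debenzylated tetraacetate (free phenols on rings A and C) | COc1cc(C[C@@]2(O)CO[C@H](c3cc(OC)c(OC(C)=O)c(-c4cc(C[C@@]5(O)CO[C@H](c6ccc(OC(C)=O)c(OC)c6)[C@H]5COC(C)=O)cc(OC)c4O)c3)[C@H]2COC(C)=O)ccc1O
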